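The ten-membered ring is cut at C2–C3. C3(OH)–C2–C1(=O) is an aldol unit, and C3 is flanked by the fully substituted carbon C4 of the C4–C5 epoxide, so the acceptor is a non-enolisable epoxy aldehyde. SmI2 turns a C1 bromomethyl ketone into a regiodefined samarium enolate that attacks this aldehyde. One operation forms C2–C3, the carbocycle and the C3 stereocentre. The precursor is a 3,4,5-trisubstituted butenolide (O, C6, C7, C11, C12) that already carries the C13 acetate and the complete C8 ester, so ring closure gives the target itself. The butenolide arises from a CrCl2/NiCl2 coupling of a (Z)-enol triflate with a cis-epoxy aldehyde.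

Key step: step 24

Numbering (germacrane): the ring carbons are C1–C10. C1 is the ketone, C3 the carbinol, C4/C5 the epoxide, C6 the lactone carbinol, C8 the ester carbinol and C10 the methyl-bearing carbon. C11, C12 and C13 are the lactone α-carbon, the lactone carbonyl and the acetoxymethyl carbon. The target is (3S,4R,5S,6S,8S,10S) with a (Z)-configured side chain.

Remark on the chemistry: both enantiomers of β-citronellene and the tert-butyldimethylsilyl ether of prop-2-yn-1-ol are taken as commercial. The C1 epimers formed in step 21 are carried on together because C1 becomes a carbonyl carbon in step 23.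

Design remark: C8 carries a silyl ether only while the alkenylchromium reagent is present, because an acyloxy group next to the C7–Cr bond could be lost by β-elimination. The final ester goes on before the vinyl group is touched, so nothing has to be done to the sensitive β-hydroxy ketone after ring closure.

Step 1
Reactants: 1 (S)-3,7-dimethylocta-1,6-diene ((S)-β-citronellene)
Product: 3 (S)-4-methylhex-5-enal, via ozonide 2 (not isolated)
Conditions: O3 (1 equiv, dye end-point), CH2Cl2, −78 °C; Me2S, −78 °C → rt
Reagents that add atoms: ozone [O-][O+]=O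
Why: Chemoselective ozonolysis, in which the electron-rich trisubstituted alkene adds ozone much faster than the monosubstituted vinyl group, so one equivalent followed by reduction of ozonide 2 should leave the vinyl group (future C1=C2) and the stereocentre (future C10) untouched.

Step 2
Reactants: 3 (S)-4-methylhex-5-enal
Product: 6 (2S,4S)-4-methylhex-5-ene-1,2-diol, via aminoxy aldehyde 4 (not isolated), via aminoxy alcohol 5 (not isolated)
Conditions: PhNO, D-proline (20 mol %), CHCl3, 4 °C; NaBH4, EtOH, 0 °C; Zn, AcOH, rt
Reagents that add atoms: nitrosobenzene O=Nc1ccccc1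
Why: Proline-catalysed α-aminoxylation (O-selective nitroso aldol reaction), in which the enamine from 3 and D-proline attacks the oxygen of nitrosobenzene held by the carboxylic acid on one enamine face, so the (S)-carbinol centre (future C8) is set by the catalyst independently of the remote methyl centre, and NaBH4 reduction followed by Zn/AcOH cleavage of the N–O bond should then give diol 6.

Step 3
Reactants: 6 (2S,4S)-4-methylhex-5-ene-1,2-diol
Product: 7 (2S,4S)-4-methyl-1,2-bis(triethylsilyloxy)hex-5-ene
Conditions: Et3SiCl, imidazole, CH2Cl2, 0 °C → rt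
Reagents that add atoms: chlorotriethylsilane CC[Si](Cl)(CC)CC
Why: Routine silyl ether formation (substitution at silicon with imidazole as base) that should cap both hydroxyl groups without touching the alkene.

Step 4
Reactants: 7 (2S,4S)-4-methyl-1,2-bis(triethylsilyloxy)hex-5-ene
Product: 8 (2S,4S)-4-methyl-2-(triethylsilyloxy)hex-5-enal
Conditions: (COCl)2, DMSO, CH2Cl2, −78 → −40 °C; Et3N, −78 → 0 °C
Reagents that add atoms: none
Why: Swern oxidation with direct oxidative desilylation, in which the chlorosulfonium salt attacks only the unhindered primary triethylsilyl ether and converts its oxygen through the alkoxysulfonium ion into the aldehyde, whereas the secondary silyl ether survives and the low temperature protects the α-stereocentre.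

Step 5
Reactants: 9 methyl acrylate, 10 4-methoxybenzyl alcohol
Product: 11 methyl 3-(4-methoxybenzyloxy)propanoate
Conditions: NaH (5 mol %), THF, 0 °C → rt
Reagents that add atoms: none
Why: Base-catalysed oxa-Michael addition of the benzylic alkoxide to the acrylate, a reversible conjugate addition that is driven by an excess of the acrylate.

Step 6
Reactants: 11 methyl 3-(4-methoxybenzyloxy)propanoate, 8 (2S,4S)-4-methyl-2-(triethylsilyloxy)hex-5-enal
Product: 13 methyl (4S,6S)-3-hydroxy-2-[(4-methoxybenzyloxy)methyl]-6-methyl-4-(triethylsilyloxy)oct-7-enoate (epimers at C2 and C3), via lithium enolate 12 (not isolated)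
Conditions: LiN(iPr)2, THF, −78 °C; then 8, −78 °C; aqueous quench at −78 °C
Reagents that add atoms: none
Why: Lithium enolate aldol addition, in which the ester enolate is made and consumed at −78 °C, where E1cB loss of the poor 4-methoxybenzyl oxide leaving group is slow, and the two new stereocentres need no control because both become sp2 carbons in steps 7 and 8.

Step 7
Reactants: 13 aldol adduct
Product: 14 methyl (4S,6S)-2-[(4-methoxybenzyloxy)methyl]-6-methyl-3-oxo-4-(triethylsilyloxy)oct-7-enoate
Conditions: Dess–Martin periodinane, NaHCO3, CH2Cl2, 0 °C → rt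
Reagents that add atoms: none
Why: Dess–Martin oxidation of the secondary alcohol under buffered, non-basic conditions, which should give the β-keto ester without β-elimination or epimerisation at the silyloxy-bearing carbon.

Step 8
Reactants: 14 β-keto ester
Product: 16 methyl (2Z,4S,6S)-2-[(4-methoxybenzyloxy)methyl]-6-methyl-4-(triethylsilyloxy)-3-(trifluoromethylsulfonyloxy)octa-2,7-dienoate, via sodium enolate 15 (not isolated)
Conditions: NaH (1 equiv), Et2O, 0 °C; Tf2O, −78 → 0 °C
Reagents that add atoms: trifluoromethanesulfonic anhydride O=S(=O)(OS(=O)(=O)C(F)(F)F)C(F)(F)F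
Why: O-Triflation of a chelated β-keto ester enolate, in which sodium bridges the enolate oxygen and the ester carbonyl and thus holds them on the same side of the C7=C11 bond, so trapping on oxygen should give the (Z)-enol triflate, while the single equivalent of base removes only the doubly activated C11 proton.

Step 9
Reactants: 17 tert-butyldimethyl(prop-2-yn-1-yloxy)silane
Product: 19 tert-butyl 4-(tert-butyldimethylsilyloxy)but-2-ynoate, via lithium acetylide 18 (not isolated)
Conditions: n-BuLi, THF, −78 °C; Boc2O, −78 °C → rt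
Reagents that add atoms: di-tert-butyl dicarbonate CC(C)(C)OC(=O)OC(=O)OC(C)(C)C
Why: Acylation of a lithium acetylide with Boc2O, a standard route to tert-butyl alkynoates in which tert-butyl carbonate is the leaving group.

Step 10
Reactants: 19 tert-butyl 4-(tert-butyldimethylsilyloxy)but-2-ynoate
Product: 20 tert-butyl (Z)-4-(tert-butyldimethylsilyloxy)-3-methylbut-2-enoate
Conditions: Me2CuLi (MeLi, CuI), THF, −78 °C; aqueous NH4Cl quench at −78 °C
Reagents that add atoms: lithium dimethylcuprate [Li+].C[Cu-]C
Why: Syn-carbocupration (conjugate addition of a lithium dialkylcuprate to an alkynoate), in which methyl and copper add to the same side of the triple bond and cold protonation of the configurationally stable alkenylcuprate should leave the silyloxymethyl group cis to the ester, the (Z)-alkene needed both for the cis-epoxide and for the side chain.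

Step 11
Reactants: 20 tert-butyl (Z)-4-(tert-butyldimethylsilyloxy)-3-methylbut-2-enoate
Product: 21 (Z)-4-(tert-butyldimethylsilyloxy)-3-methylbut-2-en-1-ol
Conditions: iBu2AlH, CH2Cl2, −78 → 0 °C; Rochelle salt
Reagents that add atoms: none
Why: 1,2-Reduction of the enoate with iBu2AlH, which should give the allylic alcohol with retention of the (Z)-geometry and leave the silyl ether intact.

Step 12
Reactants: 21 (Z)-4-(tert-butyldimethylsilyloxy)-3-methylbut-2-en-1-ol
Product: 22 [(2S,3R)-3-(tert-butyldimethylsilyloxymethyl)-3-methyloxiran-2-yl]methanol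
Conditions: Ti(OiPr)4 (10 mol %), L-(+)-diethyl tartrate (12 mol %), tBuOOH, 4 Å molecular sieves, CH2Cl2, −20 °C
Reagents that add atoms: tert-butyl hydroperoxide CC(C)(C)OO
Why: Katsuki–Sharpless asymmetric epoxidation, in which the titanium L-(+)-tartrate complex binds the allylic alcohol and tBuOOH and delivers oxygen to the alkene face that gives the (2S,3R)-epoxy alcohol (future 5S,4R), the cis relation of the two CH2O arms following from the (Z)-alkene.

Step 13
Reactants: 22 epoxy alcohol
Product: 23 (2R,3R)-3-(tert-butyldimethylsilyloxymethyl)-3-methyloxirane-2-carbaldehyde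
Conditions: Dess–Martin periodinane, NaHCO3, CH2Cl2, 0 °C
Reagents that add atoms: none
Why: Dess–Martin oxidation of the primary epoxy alcohol under buffered conditions, which should give the cis-epoxy aldehyde without epimerisation at C5 or opening of the oxirane.

Step 14
Reactants: 20 tert-butyl (Z)-4-(tert-butyldimethylsilyloxy)-3-methylbut-2-enoate
Product: 25 tert-butyl (Z)-4-acetoxy-3-methylbut-2-enoate, via hydroxy ester 24 (not isolated)
Conditions: HF·pyridine, THF, 0 °C; then pyridine, Ac2O, DMAP, 0 °C → rt
Reagents that add atoms: acetic anhydride CC(=O)OC(C)=O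
Why: Fluoride-mediated desilylation followed by acetylation in the same flask, the bulky tert-butyl ester slowing lactonisation of the (Z)-γ-hydroxy enoate 24 long enough for the hydroxyl group to be acetylated.

Step 15
Reactants: 25 tert-butyl (Z)-4-acetoxy-3-methylbut-2-enoate
Product: 26 (Z)-4-acetoxy-3-methylbut-2-enoic acid
Conditions: CF3CO2H, CH2Cl2, 0 °C
Reagents that add atoms: none
Why: Acidolysis of the tert-butyl ester (E1 loss of isobutene), which frees the acid under conditions that leave the primary acetate and the (Z)-alkene unchanged.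

Step 16
Reactants: 16 (Z)-enol triflate, 23 cis-epoxy aldehyde
Product: 28 (5S)-5-[(2S,3R)-3-(tert-butyldimethylsilyloxymethyl)-3-methyloxiran-2-yl]-3-[(4-methoxybenzyloxy)methyl]-4-[(1S,3S)-3-methyl-1-(triethylsilyloxy)pent-4-enyl]furan-2(5H)-one, via hydroxy ester 27 (not isolated)
Conditions: CrCl2 (6 equiv), NiCl2 (2 mol %), DMF, rt
Reagents that add atoms: none
Why: Nozaki–Hiyama–Kishi coupling, in which zerovalent nickel inserts into the C7–OTf bond, transmetalation gives a non-basic alkenyl reagent of trivalent chromium that tolerates the epoxide and the ethers, its non-chelated addition to 23 should follow the polar Felkin–Anh model (attack anti to the C5–O bond, past C5–H) and set (6S), and the (E)-geometry places the new alkoxide next to the methyl ester so that 27 lactonises to the butenolide.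

Step 17
Reactants: 28 butenolide (C13 4-methoxybenzyl ether)
Product: 29 the corresponding 3-(hydroxymethyl)furan-2(5H)-one (C13 alcohol; C8 triethylsilyl and C3 tert-butyldimethylsilyl ethers retained)
Conditions: DDQ, CH2Cl2/pH 7 buffer, 0 °C
Reagents that add atoms: none
Why: Oxidative cleavage of the 4-methoxybenzyl ether with DDQ (hydride abstraction, then hydrolysis of the oxocarbenium ion), a neutral method that should spare the silyl ethers, the epoxide and the vinyl group.

Step 18
Reactants: 29 C13 alcohol
Product: 30 the corresponding 3-(acetoxymethyl)furan-2(5H)-one (C13 acetate)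
Conditions: Ac2O, pyridine, DMAP (cat), CH2Cl2, 0 °C
Reagents that add atoms: acetic anhydride CC(=O)OC(C)=O
Why: Routine DMAP-catalysed acetylation of the only free hydroxyl group, which installs the C13 acetate of the target.

Step 19
Reactants: 30 C13 acetate
Product: 31 (5S)-3-(acetoxymethyl)-5-[(2S,3R)-3-(tert-butyldimethylsilyloxymethyl)-3-methyloxiran-2-yl]-4-[(1S,3S)-1-hydroxy-3-methylpent-4-enyl]furan-2(5H)-one
Conditions: HF·pyridine, pyridine, THF, 0 °C
Reagents that add atoms: none
Why: Selective fluoride desilylation, in which buffered HF·pyridine cleaves the triethylsilyl ether far faster than the tert-butyldimethylsilyl ether on the neopentyl-type C3 oxygen, and the non-basic medium disfavours acetyl migration from O13 to O8.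

Step 20
Reactants: 31 C8 alcohol, 26 (Z)-4-acetoxy-3-methylbut-2-enoic acid
Product: 33 (5S)-3-(acetoxymethyl)-4-{(1S,3S)-1-[(Z)-4-acetoxy-3-methylbut-2-enoyloxy]-3-methylpent-4-enyl}-5-[(2S,3R)-3-(tert-butyldimethylsilyloxymethyl)-3-methyloxiran-2-yl]furan-2(5H)-one, via mixed anhydride 32 (not isolated)
Conditions: 26, 2,4,6-Cl3C6H2COCl, Et3N, toluene, rt; then 31, DMAP, 0 °C → rt
Reagents that add atoms: none
Why: Yamaguchi esterification, in which the acid is activated as mixed anhydride 32 and passed by DMAP to the hindered C8 alcohol with retention at C8, the mild conditions and the β,β-disubstituted enoate making (Z)-to-(E) isomerisation and acetyl migration unlikely.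

Step 21
Reactants: 33 C8 ester with the C1=C2 vinyl group
Product: 34 the corresponding bromohydrin, 4-{(1S,3S,4RS)-1-[(Z)-4-acetoxy-3-methylbut-2-enoyloxy]-5-bromo-4-hydroxy-3-methylpentyl} analogue of 33
Conditions: NBS, THF/H2O, 0 °C, dark
Reagents that add atoms: N-bromosuccinimide O=C1CCC(=O)N1Br; water O
Why: Bromohydrin formation, in which only the electron-rich monosubstituted C1=C2 alkene attacks NBS because the butenolide and enoate alkenes are deactivated, water opens the bromonium ion at the internal carbon C1 (Markovnikov sense), and the C8 oxygen, tied up as a non-nucleophilic ester, cannot close a tetrahydrofuran.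

Step 22
Reactants: 34 bromohydrin (C3 silyl ether)
Product: 35 the corresponding C1,C3-diol, with a (2S,3R)-3-(hydroxymethyl)-3-methyloxiran-2-yl group at C5 of the furanone
Conditions: HF·pyridine, THF, 0 °C → rt
Reagents that add atoms: none
Why: Cleavage of the last silyl ether with HF·pyridine, an acidic fluoride source in which bromohydrin, esters and the trisubstituted epoxide should survive, whereas a basic fluoride source would close the bromohydrin to an epoxide.

Step 23
Reactants: 35 C1,C3-diol
Product: 36 (5S)-3-(acetoxymethyl)-4-{(1S,3S)-1-[(Z)-4-acetoxy-3-methylbut-2-enoyloxy]-5-bromo-3-methyl-4-oxopentyl}-5-[(2S,3S)-3-formyl-3-methyloxiran-2-yl]furan-2(5H)-one (C2 bromomethyl ketone and C3 epoxy aldehyde)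
Conditions: Dess–Martin periodinane (3 equiv), NaHCO3, CH2Cl2, 0 °C → rt
Reagents that add atoms: none
Why: Double Dess–Martin oxidation, in which the buffered periodinane should turn the secondary bromohydrin into the bromomethyl ketone and the primary epoxy alcohol into the aldehyde in one operation without epimerising C10 or opening the epoxide.

Step 24
Reactants: 36 bromo keto aldehyde
Product: 39 target, (3S,4R,5S,6S,8S,10S)-13-acetoxy-8-[(Z)-4-acetoxy-3-methylbut-2-enoyloxy]-4,5-epoxy-3-hydroxy-1-oxogermacr-7(11)-en-12,6-olide, via samarium enolate 37 (not isolated), via samarium aldolate 38 (not isolated)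
Conditions: SmI2 (2.2 equiv, 0.1 M in THF, slow addition), 36 (1 mM in THF), −78 °C, no HMPA, no proton source; pH 7 buffer at −78 °C
Reagents that add atoms: none
Why: Two single-electron transfers from SmI2 break the C2–Br bond and give enolate 37 of trivalent samarium at C2 only, which leaves the C10 stereocentre untouched, and the enolate carbon then adds to the C3 formyl group. The closest known reaction type is the SmI2-mediated intramolecular Reformatsky (reductive aldol) reaction of α-halo ketones with aldehydes, which has been used to close medium rings. The ten-membered carbocycle closes in a 10-(enolendo)-exo-trig mode, and the cis-epoxide and the flat lactone pre-fold the chain while high dilution suppresses intermolecular aldol addition. C3 is controlled by a chelate in which samarium holds the enolate oxygen, the aldehyde oxygen and the epoxide oxygen, so that the C=O bond lies syn to C4–O and the enolate reaches the face flanked by the small C4 methyl group, which gives (3S). The step needs chemoselective reduction of the α-bromo ketone in the presence of the epoxy aldehyde, the butenolide and three allylic or vinylogous acyloxy groups, which is secured by the much easier reduction of the C–Br bond at −78 °C, by slow addition of barely more than two equivalents and by the absence of additives that raise the reducing power. The aldol stays bound as alkoxide 38 until the cold neutral quench, which keeps it from reverting or losing water.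

Compound list
1 | (S)-3,7-dimethylocta-1,6-diene ((S)-β-citronellene) | CC(C)=CCC[C@H](C)C=C | starting material
2 | 3,3-dimethyl-5-[(3S)-3-methylpent-4-enyl]-1,2,4-trioxolane (ozonide) | CC1(C)OOC(CC[C@H](C)C=C)O1 | intermediate
3 | (S)-4-methylhex-5-enal | O=CCC[C@H](C)C=C | intermediate
4 | (2S,4S)-2-(anilinooxy)-4-methylhex-5-enal | O=C[C@@H](ONc1ccccc1)C[C@H](C)C=C | intermediate
5 | (2S,4S)-2-(anilinooxy)-4-methylhex-5-en-1-ol | OC[C@@H](ONc1ccccc1)C[C@H](C)C=C | intermediate
6 | (2S,4S)-4-methylhex-5-ene-1,2-diol | OC[C@@H](O)C[C@H](C)C=C | intermediate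
7 | (2S,4S)-4-methyl-1,2-bis(triethylsilyloxy)hex-5-ene | CC[Si](CC)(CC)OC[C@@H](O[Si](CC)(CC)CC)C[C@H](C)C=C | intermediate
8 | (2S,4S)-4-methyl-2-(triethylsilyloxy)hex-5-enal | O=C[C@@H](O[Si](CC)(CC)CC)C[C@H](C)C=C | intermediate
9 | methyl acrylate | C=CC(=O)OC | starting material
10 | 4-methoxybenzyl alcohol | COc1ccc(CO)cc1 | starting material
11 | methyl 3-(4-methoxybenzyloxy)propanoate | COC(=O)CCOCc1ccc(OC)cc1 | intermediate
12 | lithium enolate of 11 | COC(O[Li])=CCOCc1ccc(OC)cc1 | intermediate
13 | methyl (4S,6S)-3-hydroxy-2-[(4-methoxybenzyloxy)methyl]-6-methyl-4-(triethylsilyloxy)oct-7-enoate | COC(=O)C(COCc1ccc(OC)cc1)C(O)[C@@H](O[Si](CC)(CC)CC)C[C@H](C)C=C | intermediate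
14 | methyl (4S,6S)-2-[(4-methoxybenzyloxy)methyl]-6-methyl-3-oxo-4-(triethylsilyloxy)oct-7-enoate | COC(=O)C(COCc1ccc(OC)cc1)C(=O)[C@@H](O[Si](CC)(CC)CC)C[C@H](C)C=C | intermediate
15 | chelated (Z)-sodium enolate of 14 | COC(=O)/C(COCc1ccc(OC)cc1)=C(O[Na])/[C@@H](O[Si](CC)(CC)CC)C[C@H](C)C=C | intermediate
16 | methyl (2Z,4S,6S)-2-[(4-methoxybenzyloxy)methyl]-6-methyl-4-(triethylsilyloxy)-3-(trifluoromethylsulfonyloxy)octa-2,7-dienoate | COC(=O)/C(COCc1ccc(OC)cc1)=C(OS(=O)(=O)C(F)(F)F)/[C@@H](O[Si](CC)(CC)CC)C[C@H](C)C=C | intermediate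
17 | tert-butyldimethyl(prop-2-yn-1-yloxy)silane | C#CCO[Si](C)(C)C(C)(C)C | starting material
18 | lithium acetylide of 17 | [Li]C#CCO[Si](C)(C)C(C)(C)C | intermediate
19 | tert-butyl 4-(tert-butyldimethylsilyloxy)but-2-ynoate | CC(C)(C)OC(=O)C#CCO[Si](C)(C)C(C)(C)C | intermediate
20 | tert-butyl (Z)-4-(tert-butyldimethylsilyloxy)-3-methylbut-2-enoate | CC(C)(C)OC(=O)/C=C(/C)CO[Si](C)(C)C(C)(C)C | intermediate
21 | (Z)-4-(tert-butyldimethylsilyloxy)-3-methylbut-2-en-1-ol | OC/C=C(/C)CO[Si](C)(C)C(C)(C)C | intermediate
22 | [(2S,3R)-3-(tert-butyldimethylsilyloxymethyl)-3-methyloxiran-2-yl]methanol | OC[C@@H]1O[C@]1(C)CO[Si](C)(C)C(C)(C)C | intermediate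
23 | (2R,3R)-3-(tert-butyldimethylsilyloxymethyl)-3-methyloxirane-2-carbaldehyde | O=C[C@@H]1O[C@]1(C)CO[Si](C)(C)C(C)(C)C | intermediate
24 | tert-butyl (Z)-4-hydroxy-3-methylbut-2-enoate | CC(C)(C)OC(=O)/C=C(/C)CO | intermediate
25 | tert-butyl (Z)-4-acetoxy-3-methylbut-2-enoate | CC(C)(C)OC(=O)/C=C(/C)COC(C)=O | intermediate
26 | (Z)-4-acetoxy-3-methylbut-2-enoic acid | OC(=O)/C=C(/C)COC(C)=O | intermediate
27 | open-chain (E)-γ-hydroxy enoate, (6S)-alcohol from 16 and 23 (formed as its chromium alkoxide) | COC(=O)/C(COCc1ccc(OC)cc1)=C(/[C@@H](O[Si](CC)(CC)CC)C[C@H](C)C=C)[C@H](O)[C@@H]1O[C@]1(C)CO[Si](C)(C)C(C)(C)C | intermediate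
28 | butenolide with C13 4-methoxybenzyl ether, C8 triethylsilyl ether, C3 tert-butyldimethylsilyl ether and C1=C2 vinyl (4R,5S,6S,8S,10S) | COc1ccc(COCC2=C([C@@H](O[Si](CC)(CC)CC)C[C@H](C)C=C)[C@@H]([C@@H]3O[C@]3(C)CO[Si](C)(C)C(C)(C)C)OC2=O)cc1 | intermediate
29 | C13 alcohol derived from 28 | OCC1=C([C@@H](O[Si](CC)(CC)CC)C[C@H](C)C=C)[C@@H]([C@@H]2O[C@]2(C)CO[Si](C)(C)C(C)(C)C)OC1=O | intermediate
30 | C13 acetate derived from 29 | CC(=O)OCC1=C([C@@H](O[Si](CC)(CC)CC)C[C@H](C)C=C)[C@@H]([C@@H]2O[C@]2(C)CO[Si](C)(C)C(C)(C)C)OC1=O | intermediate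
31 | C8 alcohol derived from 30 | CC(=O)OCC1=C([C@@H](O)C[C@H](C)C=C)[C@@H]([C@@H]2O[C@]2(C)CO[Si](C)(C)C(C)(C)C)OC1=O | intermediate
32 | (Z)-4-acetoxy-3-methylbut-2-enoic 2,4,6-trichlorobenzoic anhydride | O=C(/C=C(/C)COC(C)=O)OC(=O)c1c(Cl)cc(Cl)cc1Cl | intermediate
33 | C8 (Z)-4-acetoxy-3-methylbut-2-enoate derived from 31 | CC(=O)OCC1=C([C@@H](OC(=O)/C=C(/C)COC(C)=O)C[C@H](C)C=C)[C@@H]([C@@H]2O[C@]2(C)CO[Si](C)(C)C(C)(C)C)OC1=O | intermediate
34 | C1-hydroxy C2-bromide (bromohydrin, both C1 epimers) derived from 33 | CC(=O)OCC1=C([C@@H](OC(=O)/C=C(/C)COC(C)=O)C[C@H](C)C(O)CBr)[C@@H]([C@@H]2O[C@]2(C)CO[Si](C)(C)C(C)(C)C)OC1=O | intermediate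
35 | C1,C3-diol derived from 34 | CC(=O)OCC1=C([C@@H](OC(=O)/C=C(/C)COC(C)=O)C[C@H](C)C(O)CBr)[C@@H]([C@@H]2O[C@]2(C)CO)OC1=O | intermediate
36 | key-step precursor: C2 bromomethyl ketone and C3 epoxy aldehyde on the butenolide | CC(=O)OCC1=C([C@@H](OC(=O)/C=C(/C)COC(C)=O)C[C@H](C)C(=O)CBr)[C@@H]([C@@H]2O[C@]2(C)C=O)OC1=O | intermediate
37 | C1=C2 diiodosamarium enolate of 36 | CC(=O)OCC1=C([C@@H](OC(=O)/C=C(/C)COC(C)=O)C[C@H](C)C(=C)O[Sm](I)I)[C@@H]([C@@H]2O[C@]2(C)C=O)OC1=O | intermediate
38 | C3 diiodosamarium alkoxide of the target | CC(=O)OCC1=C2[C@@H](OC(=O)/C=C(/C)COC(C)=O)C[C@H](C)C(=O)C[C@H](O[Sm](I)I)[C@@]3(C)O[C@H]3[C@H]2OC1=O | intermediate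
39 | CNP0232076.1 | CC(=O)OCC1=C2[C@@H](OC(=O)/C=C(/C)COC(C)=O)C[C@H](C)C(=O)C[C@H](O)[C@@]3(C)O[C@H]3[C@H]2OC1=O | target

Total step count: 24.
Longest linear sequence: 16 steps (1 → 39 through steps 1–4, 6–8 and 16–24).

Steps most likely to fail

Step 24 (ring closure). The reductant may also attack the epoxy aldehyde or the acyloxy-substituted butenolide, the enolate may be protonated or react between molecules, or it may add to the wrong aldehyde face. The fallback makes the enolate without a reductant and sets out from 33.
- Tsuji–Wacker oxidation (PdCl2, CuCl, O2, DMF/H2O) of the vinyl group should give the methyl ketone F1.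
- HF·pyridine should free the hydroxy ketone F2, and Dess–Martin oxidation should give the keto aldehyde F3.
- Cy2BCl/Et3N at high dilution, or one enantiomer of Ipc2BCl if reagent control of C3 is needed, enolises kinetically at the methyl group to the dicyclohexylboron enolate F4.
- F4 closes the ring in a boron aldol reaction through a cyclic transition state, and mild work-up with diethanolamine returns to the route at 39.

Step 16 (fragment coupling). Insertion into the fully substituted triflate may be slow, so that protonation of the alkenyl metal or reduction of the epoxy aldehyde by divalent chromium takes over, and facial selectivity at C6 may be poor. The fallback replaces carbonyl addition by acylation and reduction and sets out from 16 and 22.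
- (Me3Sn)2, Pd(PPh3)4 and LiCl should convert 16 into the alkenylstannane F5.
- TEMPO/PhI(OAc)2 in aqueous MeCN should oxidise 22 to the epoxy acid F6, which 1-chloro-N,N,2-trimethylpropenylamine turns into the acid chloride F7.
- Stille acylation of F5 with F7 under zerovalent palladium catalysis should give the epoxy enone F8.
- Zn(BH4)2 reduces F8 through a chelate of the ketone and epoxide oxygens, with hydride delivered from the C5–H side. This should give the (6S)-alcohol 27, which lactonises, so the route is rejoined at 28.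

Step 21 (bromohydrin). Water may open the bromonium ion at the wrong carbon next to the branched C10, or a neighbouring oxygen function may take part. The fallback sets out from 33.
- OsO4 (cat)/NMO dihydroxylates only the electron-rich vinyl group to the C1,C2-diol F9.
- Bu2SnO-catalysed tosylation (TsCl, Et3N) picks the primary hydroxyl group and gives the C2 tosylate F10.
- LiBr in acetone displaces the tosylate, and the route is rejoined at 34.

Further compounds
F1 | step 24 | methyl ketone (C1 ketone, C2 methyl, C3 silyl ether) | CC(=O)OCC1=C([C@@H](OC(=O)/C=C(/C)COC(C)=O)C[C@H](C)C(C)=O)[C@@H]([C@@H]2O[C@]2(C)CO[Si](C)(C)C(C)(C)C)OC1=O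
F2 | step 24 | hydroxy ketone (C3 alcohol) | CC(=O)OCC1=C([C@@H](OC(=O)/C=C(/C)COC(C)=O)C[C@H](C)C(C)=O)[C@@H]([C@@H]2O[C@]2(C)CO)OC1=O
F3 | step 24 | keto aldehyde | CC(=O)OCC1=C([C@@H](OC(=O)/C=C(/C)COC(C)=O)C[C@H](C)C(C)=O)[C@@H]([C@@H]2O[C@]2(C)C=O)OC1=O
F4 | step 24 | dicyclohexylboron enolate | CC(=O)OCC1=C([C@@H](OC(=O)/C=C(/C)COC(C)=O)C[C@H](C)C(=C)OB(C2CCCCC2)C2CCCCC2)[C@@H]([C@@H]2O[C@]2(C)C=O)OC1=O
F5 | step 16 | alkenylstannane | COC(=O)/C(COCc1ccc(OC)cc1)=C([Sn](C)(C)C)/[C@@H](O[Si](CC)(CC)CC)C[C@H](C)C=C
F6 | step 16 | epoxy acid | OC(=O)[C@@H]1O[C@]1(C)CO[Si](C)(C)C(C)(C)C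
F7 | step 16 | acid chloride | ClC(=O)[C@@H]1O[C@]1(C)CO[Si](C)(C)C(C)(C)C
F8 | step 16 | epoxy enone | COC(=O)/C(COCc1ccc(OC)cc1)=C(/[C@@H](O[Si](CC)(CC)CC)C[C@H](C)C=C)C(=O)[C@@H]1O[C@]1(C)CO[Si](C)(C)C(C)(C)C
F9 | step 21 | C1,C2-diol | CC(=O)OCC1=C([C@@H](OC(=O)/C=C(/C)COC(C)=O)C[C@H](C)C(O)CO)[C@@H]([C@@H]2O[C@]2(C)CO[Si](C)(C)C(C)(C)C)OC1=O
F10 | step 21 | C2 tosylate | CC(=O)OCC1=C([C@@H](OC(=O)/C=C(/C)COC(C)=O)C[C@H](C)C(O)COS(=O)(=O)c2ccc(C)cc2)[C@@H]([C@@H]2O[C@]2(C)CO[Si](C)(C)C(C)(C)C)OC1=O
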